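**Plan**
- Feature: in the oxolane (O1, C2 veratryl, C3 bearing C6, C4 bearing C7, C5) C3 and C4 each carry one exocyclic carbon and C5 is a methylene on oxygen, so C2–C3–C4–C7 is a 1,4-dioxygenated but-2-yne (C3≡C4) whose free C2 hydroxyl can steer a carbon nucleophile to C3 and a metal to C4.
- Retrosynthetic cuts, in order: C6–OH back to C6–Si; C3–H and C4–H back to the C3=C4 enone; C7=O back to a silyl ether; O1–C5; then C3–C6 and C4–C5 together; finally C2–C3 and C4–C7, which leaves acetylene and the two aryl aldehydes.
- Forward: ethynyl Grignard addition to 3,4,5-trimethoxybenzaldehyde (C4–C7), silylation, enantioselective alkynylation of veratraldehyde (C2–C3), anti-carbomagnesiation with formaldehyde capture, O1–C5 etherification that closes the only new ring, C7 unmasking and oxidation, conjugate reduction, Tamao–Fleming oxidation.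
- Stereochemistry: C2 comes from the (R)-BINOL–titanium alkynylation and is kept because O1 acts as the nucleophile; the alkene geometry comes from anti addition and retentive capture; C3 comes from hydride delivery trans to the C2 aryl; C4 comes from base equilibration trans to C3.

Key step: step 5

Remarks: atom labels C2–C7 follow the oxolane numbering of the target throughout. C7 is carried as a mixture of both epimers until it becomes the ketone in step 8. Benzyl(chloromethyl)dimethylsilane is taken as a commercial reagent. Two spectator groups are chosen for the endgame: a triethylsilyl ether on the C7 oxygen and a benzyldimethylsilyl group on C6.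

**Step 1**
Reactants: 1 3,4,5-trimethoxybenzaldehyde; 2 ethynylmagnesium bromide
Product: 3 rac-1-(3,4,5-trimethoxyphenyl)prop-2-yn-1-ol
Conditions: THF, 0 °C → rt; aq. NH4Cl
Reagents that add atoms: none
Why: Grignard 1,2-addition of an acetylide to an aryl aldehyde forms C4–C7; the carbinol C7 is racemic, which is harmless because it ends as the ketone.

**Step 2**
Reactants: 3 rac-1-(3,4,5-trimethoxyphenyl)prop-2-yn-1-ol
Product: 4 rac-triethyl{[1-(3,4,5-trimethoxyphenyl)prop-2-yn-1-yl]oxy}silane
Conditions: Et3SiCl, imidazole, DMF, 0 °C → rt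
Reagents that add atoms: chlorotriethylsilane, CC[Si](Cl)(CC)CC
Why: Imidazole-promoted O-silylation leaves only the later C2 hydroxyl free to direct the carbomagnesiation, and a triethylsilyl ether is chosen because it can be removed later without the fluoride that would also cleave the benzylsilane.

**Step 3**
Reactants: 4 rac-triethyl{[1-(3,4,5-trimethoxyphenyl)prop-2-yn-1-yl]oxy}silane; 5 veratraldehyde (3,4-dimethoxybenzaldehyde)
Product: 7 (1S)-1-(3,4-dimethoxyphenyl)-4-(triethylsilyloxy)-4-(3,4,5-trimethoxyphenyl)but-2-yn-1-ol (both C4 epimers; chain C1 = C2 and chain C4 = C7), via alkynyl(ethyl)zinc reagent 6 (not isolated)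
Conditions: 4 (2 equiv), Et2Zn (2 equiv), toluene, reflux; then (R)-BINOL (20 mol %), Ti(OiPr)4 (50 mol %), Et2O, rt; then 5, rt; aq. NH4Cl
Reagents that add atoms: none
Why: Titanium–BINOLate-catalysed enantioselective addition of an alkynylzinc reagent to an aromatic aldehyde forms C2–C3 and sets C2; (R)-BINOL is expected to direct the alkynyl group to the Re face of the aldehyde and so give the S carbinol (sense assigned by analogy with aryl aldehyde alkynylations of this type, to be checked on the product, the antipodal ligand being equally available), while C7 stays epimeric and the excess of 4 is recoverable.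

**Step 4**
Reactants: 8 benzyl(chloromethyl)dimethylsilane
Product: 9 [(benzyldimethylsilyl)methyl]magnesium chloride
Conditions: Mg turnings, BrCH2CH2Br (cat.), THF, 40 °C → reflux
Reagents that add atoms: magnesium, [Mg]
Why: Magnesium insertion into an α-chloromethylsilane is a standard Grignard formation, and the benzyldimethylsilyl group is a hydroxyl surrogate that tolerates Grignard reagents, alkoxides, mild acid and oxidants, whereas an alkoxysilyl group would be captured by the neighbouring C2 or C7 oxygen.

**Step 5**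
Reactants: 7 (1S)-1-(3,4-dimethoxyphenyl)-4-(triethylsilyloxy)-4-(3,4,5-trimethoxyphenyl)but-2-yn-1-ol; 9 [(benzyldimethylsilyl)methyl]magnesium chloride; 10 formaldehyde
Product: 12 (1S,2Z)-2-[(benzyldimethylsilyl)methyl]-1-(3,4-dimethoxyphenyl)-3-[(triethylsilyloxy)(3,4,5-trimethoxyphenyl)methyl]but-2-ene-1,4-diol, via alkenylmagnesium chelate 11 (not isolated)
Conditions: 9 (3.5 equiv), CuI (10 mol %), THF, 0 °C → reflux; then CH2O (g, from cracked paraformaldehyde), −20 → 0 °C; aq. NH4Cl
Reagents that add atoms: none
Why: The first equivalent of 9 deprotonates the C2 hydroxyl, and the resulting magnesium alkoxide directs a second silylmethyl group (CuI-assisted) to the proximal alkyne carbon C3 in an anti sense, leaving magnesium on C4 inside the five-membered oxamagnesacycle 11; formaldehyde then replaces the C4–Mg bond with retention and creates C4–C5. The closest known reaction type is the hydroxyl-directed anti-carbomagnesiation of propargylic alcohols with (silylmethyl)magnesium halides followed by electrophilic capture of the chelated alkenylmagnesium. No ring is closed and no stereocentre is created; C2 is untouched and C7 remains epimeric. The step needs regioselectivity (carbon to C3, not C4) and anti geometry (C2 and C5 cis, the Z alkene), and both are secured by the single free alkoxide at C2, the C7 oxygen being masked as a bulky, weakly coordinating silyl ether. β-Elimination of that silyloxy group from the C4–Mg bond is disfavoured because allylic strain keeps the C7–O bond out of the plane of the C4–Mg bond. The benzyldimethylsilyl group on C6 cannot be attacked by the neighbouring alkoxides, so the diol is obtained as a defined open-chain compound.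

**Step 6**
Reactants: 12 (1S,2Z)-2-[(benzyldimethylsilyl)methyl]-1-(3,4-dimethoxyphenyl)-3-[(triethylsilyloxy)(3,4,5-trimethoxyphenyl)methyl]but-2-ene-1,4-diol
Product: 14 (2S)-3-[(benzyldimethylsilyl)methyl]-2-(3,4-dimethoxyphenyl)-4-[(triethylsilyloxy)(3,4,5-trimethoxyphenyl)methyl]-2,5-dihydrofuran, via primary monotosylate 13 (not isolated)
Conditions: TsCl (1.1 equiv), Et3N, DMAP (10 mol %), CH2Cl2, −20 °C → rt
Reagents that add atoms: none
Why: Selective sulfonylation of the primary allylic hydroxyl followed by intramolecular Williamson etherification (5-exo-tet) by the cis-disposed C2 hydroxyl closes the oxolane ring as its 2,5-dihydro form; the C2–O bond is never broken, so C2 keeps its configuration, and neither fluoride nor a metal alkoxide is present to trigger 1,4-elimination of the allylsilane.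

**Step 7**
Reactants: 14 (2S)-3-[(benzyldimethylsilyl)methyl]-2-(3,4-dimethoxyphenyl)-4-[(triethylsilyloxy)(3,4,5-trimethoxyphenyl)methyl]-2,5-dihydrofuran
Product: 15 (2S)-3-[(benzyldimethylsilyl)methyl]-2-(3,4-dimethoxyphenyl)-4-[hydroxy(3,4,5-trimethoxyphenyl)methyl]-2,5-dihydrofuran
Conditions: PPTS (10 mol %), MeOH/CH2Cl2, 0 °C
Reagents that add atoms: none
Why: Acid-catalysed methanolysis of a triethylsilyl ether proceeds at silicon under conditions mild enough to spare the benzylsilane, the allylsilane and the benzylic ring ether.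

**Step 8**
Reactants: 15 (2S)-3-[(benzyldimethylsilyl)methyl]-2-(3,4-dimethoxyphenyl)-4-[hydroxy(3,4,5-trimethoxyphenyl)methyl]-2,5-dihydrofuran
Product: 16 (2S)-3-[(benzyldimethylsilyl)methyl]-2-(3,4-dimethoxyphenyl)-4-(3,4,5-trimethoxybenzoyl)-2,5-dihydrofuran
Conditions: MnO2 (activated), CH2Cl2, rt
Reagents that add atoms: none
Why: MnO2 oxidation of a secondary alcohol that is both allylic and benzylic gives the tetrasubstituted enone under neutral conditions, which converges the C7 epimers and avoids base that could move the alkene through the acidic C2–H.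

**Step 9**
Reactants: 16 (2S)-3-[(benzyldimethylsilyl)methyl]-2-(3,4-dimethoxyphenyl)-4-(3,4,5-trimethoxybenzoyl)-2,5-dihydrofuran
Product: 18 (2R,3S,4S)-3-[(benzyldimethylsilyl)methyl]-2-(3,4-dimethoxyphenyl)-4-(3,4,5-trimethoxybenzoyl)oxolane, via silyl enol ether 17 (not isolated)
Conditions: Cu(OAc)2·H2O (5 mol %), 1,2-bis(diphenylphosphino)benzene (5 mol %), (EtO)2MeSiH (1.5 equiv), toluene, rt; then K2CO3, MeOH, rt
Reagents that add atoms: none
Why: Phosphine-ligated copper hydride conjugate reduction (hydrocupration, then silyl transfer to the enolate) delivers hydride to C3 on the face opposite the C2 aryl, which puts C6 cis to that aryl (3S), and carbonate-mediated methanolysis of the silyl enol ether protonates the enolisable C4 reversibly so that the aroyl group settles trans to C6 (4S).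

**Step 10**
Reactants: 18 (2R,3S,4S)-3-[(benzyldimethylsilyl)methyl]-2-(3,4-dimethoxyphenyl)-4-(3,4,5-trimethoxybenzoyl)oxolane
Product: 20 [(3S,4R,5R)-5-(3,4-dimethoxyphenyl)-4-(hydroxymethyl)oxolan-3-yl](3,4,5-trimethoxyphenyl)methanone (the target; 2R,3R,4S in the oxolane numbering used here), via dimethylsilanol 19 (not isolated)
Conditions: TBAF, THF, 0 °C → rt; then KHCO3, 30 % aq. H2O2, MeOH, rt
Reagents that add atoms: hydrogen peroxide, OO
Why: Tamao–Fleming oxidation: fluoride cleaves the benzyl–silicon bond to give a silanol, and basic hydrogen peroxide then induces 1,2-migration of C6 from silicon to oxygen, which touches no stereocentre (C3 changes only its descriptor from S to R), to give the target.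

**Compound list**
1 | 3,4,5-trimethoxybenzaldehyde | COc1cc(C=O)cc(OC)c1OC | starting material
2 | ethynylmagnesium bromide | C#C[Mg]Br | starting material
3 | rac-1-(3,4,5-trimethoxyphenyl)prop-2-yn-1-ol | COc1cc(C(O)C#C)cc(OC)c1OC | intermediate
4 | rac-triethyl{[1-(3,4,5-trimethoxyphenyl)prop-2-yn-1-yl]oxy}silane | CC[Si](CC)(CC)OC(C#C)c1cc(OC)c(OC)c(OC)c1 | intermediate
5 | veratraldehyde (3,4-dimethoxybenzaldehyde) | COc1ccc(C=O)cc1OC | starting material
6 | ethyl[3-(triethylsilyloxy)-3-(3,4,5-trimethoxyphenyl)prop-1-yn-1-yl]zinc | CC[Zn]C#CC(O[Si](CC)(CC)CC)c1cc(OC)c(OC)c(OC)c1 | intermediate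
7 | (1S)-1-(3,4-dimethoxyphenyl)-4-(triethylsilyloxy)-4-(3,4,5-trimethoxyphenyl)but-2-yn-1-ol (both C4 epimers) | COc1ccc([C@H](O)C#CC(O[Si](CC)(CC)CC)c2cc(OC)c(OC)c(OC)c2)cc1OC | intermediate
8 | benzyl(chloromethyl)dimethylsilane | C[Si](C)(CCl)Cc1ccccc1 | starting material
9 | [(benzyldimethylsilyl)methyl]magnesium chloride | C[Si](C)(C[Mg]Cl)Cc1ccccc1 | intermediate
10 | formaldehyde | C=O | starting material
11 | five-membered magnesium alkoxide chelate with Mg on C4 and the silylmethyl group on C3, (S) at C2 | COc1ccc([C@@H]2O[Mg]C(C(O[Si](CC)(CC)CC)c3cc(OC)c(OC)c(OC)c3)=C2C[Si](C)(C)Cc2ccccc2)cc1OC | intermediate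
12 | (1S,2Z)-2-[(benzyldimethylsilyl)methyl]-1-(3,4-dimethoxyphenyl)-3-[(triethylsilyloxy)(3,4,5-trimethoxyphenyl)methyl]but-2-ene-1,4-diol | COc1ccc([C@H](O)/C(C[Si](C)(C)Cc2ccccc2)=C(\CO)C(O[Si](CC)(CC)CC)c2cc(OC)c(OC)c(OC)c2)cc1OC | intermediate
13 | primary (C5) p-toluenesulfonate of diol 12 | COc1ccc([C@H](O)/C(C[Si](C)(C)Cc2ccccc2)=C(\COS(=O)(=O)c2ccc(C)cc2)C(O[Si](CC)(CC)CC)c2cc(OC)c(OC)c(OC)c2)cc1OC | intermediate
14 | (2S)-3-[(benzyldimethylsilyl)methyl]-2-(3,4-dimethoxyphenyl)-4-[(triethylsilyloxy)(3,4,5-trimethoxyphenyl)methyl]-2,5-dihydrofuran | COc1ccc([C@@H]2OCC(C(O[Si](CC)(CC)CC)c3cc(OC)c(OC)c(OC)c3)=C2C[Si](C)(C)Cc2ccccc2)cc1OC | intermediate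
15 | (2S)-3-[(benzyldimethylsilyl)methyl]-2-(3,4-dimethoxyphenyl)-4-[hydroxy(3,4,5-trimethoxyphenyl)methyl]-2,5-dihydrofuran | COc1ccc([C@@H]2OCC(C(O)c3cc(OC)c(OC)c(OC)c3)=C2C[Si](C)(C)Cc2ccccc2)cc1OC | intermediate
16 | (2S)-3-[(benzyldimethylsilyl)methyl]-2-(3,4-dimethoxyphenyl)-4-(3,4,5-trimethoxybenzoyl)-2,5-dihydrofuran | COc1ccc([C@@H]2OCC(C(=O)c3cc(OC)c(OC)c(OC)c3)=C2C[Si](C)(C)Cc2ccccc2)cc1OC | intermediate
17 | diethoxy(methyl)silyl enol ether (C4=C7, geometry not defined) of the (2R,3S)-configured ketone 18 | COc1ccc([C@@H]2OCC(=C(O[Si](C)(OCC)OCC)c3cc(OC)c(OC)c(OC)c3)[C@@H]2C[Si](C)(C)Cc2ccccc2)cc1OC | intermediate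
18 | (2R,3S,4S)-3-[(benzyldimethylsilyl)methyl]-2-(3,4-dimethoxyphenyl)-4-(3,4,5-trimethoxybenzoyl)oxolane (2,3-cis, 3,4-trans) | COc1ccc([C@@H]2OC[C@@H](C(=O)c3cc(OC)c(OC)c(OC)c3)[C@@H]2C[Si](C)(C)Cc2ccccc2)cc1OC | intermediate
19 | (2R,3S,4S)-2-(3,4-dimethoxyphenyl)-3-[(hydroxydimethylsilyl)methyl]-4-(3,4,5-trimethoxybenzoyl)oxolane | COc1ccc([C@@H]2OC[C@@H](C(=O)c3cc(OC)c(OC)c(OC)c3)[C@@H]2C[Si](C)(C)O)cc1OC | intermediate
20 | [(3S,4R,5R)-5-(3,4-dimethoxyphenyl)-4-(hydroxymethyl)oxolan-3-yl](3,4,5-trimethoxyphenyl)methanone | COc1ccc([C@@H]2OC[C@@H](C(=O)c3cc(OC)c(OC)c(OC)c3)[C@@H]2CO)cc1OC | target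

**Step count**
Total: 10 steps. Longest linear sequence: 9 steps (1, 2, 3, 5, 6, 7, 8, 9, 10) from 3,4,5-trimethoxybenzaldehyde; step 4 is a one-step side branch.

**Steps most likely to fail**

Step 5. The hindered internal alkyne may be carbometalated slowly. The alkenylmagnesium may lose the C7 silyloxy group by β-elimination to an allene. The crowded C4–Mg bond may also be captured incompletely by gaseous formaldehyde, so that protonation on work-up leaves C4 without C5. The fallback sets out from 7 and 9 and keeps the alkoxide-directed carbomagnesiation, but chelate 11 is captured with CO2 (1 atm, −20 °C → rt; aq. NH4Cl), a small and irreversible electrophile. The cis hydroxy acid lactonises to the butenolide (5S)-4-[(benzyldimethylsilyl)methyl]-5-(3,4-dimethoxyphenyl)-3-[(triethylsilyloxy)(3,4,5-trimethoxyphenyl)methyl]furan-2(5H)-one F1, whose ring also proves the alkene geometry. Reduction with i-Bu2AlH (CH2Cl2, −78 → 0 °C) opens the lactone to diol 12, where the route continues.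

Step 9. The fully substituted β-carbon C3 may resist hydrocupration, or hydride may be delivered with poor facial selectivity or to the carbonyl group. The fallback sets out from 16 and replaces hydride conjugate addition by homogeneous hydrogenation with [Ir(cod)(PCy3)(py)]PF6 under H2 in CH2Cl2. This should add both hydrogens to the face opposite the C2 aryl without hydrogenolysis of the benzylic ether and give the all-cis ketone (2R,3S,4R)-3-[(benzyldimethylsilyl)methyl]-2-(3,4-dimethoxyphenyl)-4-(3,4,5-trimethoxybenzoyl)oxolane F2. K2CO3 in MeOH then epimerises C4 and brings the route back to 18.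

Step 7. Acid may ionise the allylic, benzylic C7–O bond of the liberated alcohol, with loss of the allylsilane by 1,4-elimination to a diene, or may solvolyse the C2–O1 bond and erode C2. The fallback sets out from 14 and does not hydrolyse the silyl ether at all. 2-Iodoxybenzoic acid (IBX) in DMSO at rt cleaves the triethylsilyl ether and oxidises the benzylic alcohol in the same flask, so that the route is rejoined at enone 16 and steps 7 and 8 are merged. This detour makes no compound outside the list (F0).

**Further compounds**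
F1 | step 5 | (5S)-4-[(benzyldimethylsilyl)methyl]-5-(3,4-dimethoxyphenyl)-3-[(triethylsilyloxy)(3,4,5-trimethoxyphenyl)methyl]furan-2(5H)-one | COc1ccc([C@@H]2OC(=O)C(C(O[Si](CC)(CC)CC)c3cc(OC)c(OC)c(OC)c3)=C2C[Si](C)(C)Cc2ccccc2)cc1OC
F2 | step 9 | (2R,3S,4R)-3-[(benzyldimethylsilyl)methyl]-2-(3,4-dimethoxyphenyl)-4-(3,4,5-trimethoxybenzoyl)oxolane | COc1ccc([C@@H]2OC[C@H](C(=O)c3cc(OC)c(OC)c(OC)c3)[C@@H]2C[Si](C)(C)Cc2ccccc2)cc1OC
F0 | step 7 | none | none
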